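**Retrosynthetic overview**

- Feature: in ring A the carbons C2 (OH), C3 (Cl) and C4 (OMe) form an oxygen–chlorine–oxygen triad, with H on C5 and propyl on C6. This is the imprint of a 2-chloro-1,1,3-trioxygenated butadiene (C2–C5) on a propyl-bearing alkynoate (C1 and C6).
- Last disconnection: the ring B carboxylic acid is released from its tert-butyl ester by acidolysis.
- Key disconnection: ring A bonds C1–C2 and C5–C6 are cut, leading back to a chlorinated silyl ketene acetal diene and the hex-2-ynoate ester of the ring B phenol. The depside ester link is already in the dienophile, and ring A is the only ring formed.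
- Ring B is taken as an arene: 5-propylresorcinol is carboxylated, the acid is tert-butylated and the free 4-hydroxyl is acylated with hex-2-ynoic acid.
- The diene comes from methyl 2-chloroacetoacetate by enol etherification and O-silylation of its dienolate, so chlorine and the methyl ether arrive with the diene.

Key step: step 6

Remark on the chemistry: the target has no stereocentre. The hydrogen-bonded ring B phenol of the ynoate would protonate the ketene acetal diene, so it is masked in the flask as a trimethylsilyl ether that the acidic work-up of the same step removes.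

**Step 1**
Reactants: 1 methyl 2-chloroacetoacetate
Product: 3 methyl 2-chloro-3-methoxybut-2-enoate (E/Z mixture), via dimethyl ketal 2 (not isolated)
Conditions: HC(OMe)3, cat. H2SO4, MeOH, rt; then cat. TsOH, distil (−MeOH)
Reagents that add atoms: trimethyl orthoformate, COC(OC)OC
Why: Acid-catalysed ketalisation of the ketone with the orthoester as water scavenger, then acid-catalysed loss of methanol into conjugation with the ester, is the standard enol etherification of acetoacetates; the ester and the C–Cl bond are not touched and both alkene geometries lead to the same dienolate.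

**Step 2**
Reactants: 3 methyl 2-chloro-3-methoxybut-2-enoate
Product: 5 2-chloro-1,3-dimethoxy-1-(trimethylsilyloxy)buta-1,3-diene, via lithium dienolate 4 (not isolated)
Conditions: LiN(i-Pr)2 (commercial solution), THF, −78 °C; then Me3SiCl, −78 °C → rt; pentane, filter, distil under reduced pressure
Reagents that add atoms: chlorotrimethylsilane, C[Si](C)(C)Cl
Why: Kinetic γ-deprotonation of the β-methoxy enoate gives the extended dienolate and O-silylation traps it as the vinylogous ketene acetal, the standard preparation of Brassard-type dienes; there is no α-hydrogen and the vinylic chlorine is inert to the amide base at −78 °C.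

**Step 3**
Reactants: 6 5-propylresorcinol
Product: 7 2,4-dihydroxy-6-propylbenzoic acid
Conditions: MeOMgOCO2Me (2 M in DMF), 120 °C, N2 stream; then ice-cold aq. HCl
Reagents that add atoms: methyl magnesium carbonate, COC(=O)O[Mg]OC
Why: Kolbe–Schmitt-type carboxylation in which the magnesium phenoxide delivers CO2 to the ring carbon ortho to one hydroxyl and para to the other, and chelation of the salicylate to magnesium pulls the equilibrium forward, as is established for 5-alkylresorcinols.

**Step 4**
Reactants: 7 2,4-dihydroxy-6-propylbenzoic acid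
Product: 8 tert-butyl 2,4-dihydroxy-6-propylbenzoate
Conditions: i-PrN=C(Ot-Bu)NHi-Pr, CH2Cl2, rt
Reagents that add atoms: O-tert-butyl-N,N'-diisopropylisourea, CC(C)N=C(NC(C)C)OC(C)(C)C
Why: Isourea esterification, in which the acid protonates the isourea and the carboxylate is O-alkylated by tert-butyl transfer within the ion pair, is a reaction at oxygen that is indifferent to the two ortho substituents and should leave the far less acidic phenols alone.

**Step 5**
Reactants: 8 tert-butyl 2,4-dihydroxy-6-propylbenzoate; 9 hex-2-ynoic acid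
Product: 10 tert-butyl 4-(hex-2-ynoyloxy)-2-hydroxy-6-propylbenzoate
Conditions: DCC, DMAP (cat.), CH2Cl2, 0 °C → rt
Reagents that add atoms: none
Why: Steglich esterification should acylate only the 4-hydroxyl, because the 2-hydroxyl is held in a hydrogen bond to the ester carbonyl and is flanked by the tert-butyl ester; low temperature and little DMAP limit conjugate addition to the ynoate.

**Step 6**
Reactants: 10 tert-butyl 4-(hex-2-ynoyloxy)-2-hydroxy-6-propylbenzoate; 5 2-chloro-1,3-dimethoxy-1-(trimethylsilyloxy)buta-1,3-diene
Product: 14 tert-butyl 4-(3-chloro-2-hydroxy-4-methoxy-6-propylbenzoyloxy)-2-hydroxy-6-propylbenzoate, via ring B trimethylsilyl ether 11 (not isolated), via cyclohexadiene ketal cycloadduct 12 (not isolated), via bis(trimethylsilyl) depside 13 (not isolated)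
Conditions: MeC(OSiMe3)=NSiMe3 (BSA), toluene, 60 °C, evaporate; then 5 (3 equiv, in portions), toluene, 110–120 °C, sealed tube, argon; then 0.5 M HCl, THF, rt
Reagents that add atoms: none
Why: The electron-rich diene 5 and the acceptor alkyne of 11 should combine in a normal-electron-demand Diels–Alder reaction, concerted but strongly asynchronous (at the limit a Mukaiyama–Michael addition followed by 6-exo-trig closure of the allenoate carbon onto the methoxy(silyloxy)carbenium carbon), in which the diene CH2 bonds to the propyl-bearing β-carbon (ring A C5–C6) and the ketene acetal carbon to the α-carbon (ring A C1–C2) to give the cyclohexa-1,4-diene 12. The closest known reaction type is the Diels–Alder benzannulation of 1,1,3-trioxygenated butadienes with alk-2-ynoates, which gives 6-alkylresorcylates after loss of an alcohol. Ring A is the only ring closed, as a six-membered carbocycle by intermolecular [4+2] addition, and it becomes aromatic when 12 loses methanol by 1,4-elimination across the ketal carbon and the CH2 group to give 13. No stereocentre remains, since the ketal carbon of 12 forms as a racemate and is flattened on aromatisation. The step needs a single orientation, and matched polarisation secures it: the largest HOMO coefficient of 5 is on the CH2 terminus and the largest LUMO coefficient of 11 on the β-carbon (the aryl ester lowers that LUMO), while chlorine on the central diene carbon can only end on C3 between the two oxygens. The ring B phenol is silylated first so that it cannot protonate the ketene acetal, and dilute acid at the end should cleave both aryl silyl ethers, and any surviving silyl ketal through its hemiketal with loss of methanol, without touching the tert-butyl ester or the depside ester.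

**Step 7**
Reactants: 14 tert-butyl 4-(3-chloro-2-hydroxy-4-methoxy-6-propylbenzoyloxy)-2-hydroxy-6-propylbenzoate
Product: 15 3-chlorodivaricatic acid, 4-(3-chloro-2-hydroxy-4-methoxy-6-propylbenzoyloxy)-2-hydroxy-6-propylbenzoic acid
Conditions: CF3CO2H, Et3SiH, CH2Cl2, 0 °C → rt; evaporate, crystallise
Reagents that add atoms: none
Why: Acidolysis of the tert-butyl ester by the AAL1 path, with the tert-butyl cation reduced by Et3SiH to isobutane before it can alkylate the electron-rich rings, should leave the aryl ester, the methyl ether and the aryl chloride untouched.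

**Compound list**

1 | methyl 2-chloroacetoacetate (racemic) | CC(=O)C(Cl)C(=O)OC | starting material
2 | methyl 2-chloro-3,3-dimethoxybutanoate (racemic) | COC(=O)C(Cl)C(C)(OC)OC | intermediate
3 | methyl 2-chloro-3-methoxybut-2-enoate (E/Z mixture) | COC(=O)C(Cl)=C(C)OC | intermediate
4 | lithium 2-chloro-1,3-dimethoxybuta-1,3-dien-1-olate | C=C(OC)C(Cl)=C(OC)[O-].[Li+] | intermediate
5 | 2-chloro-1,3-dimethoxy-1-(trimethylsilyloxy)buta-1,3-diene (either geometry at the ketene acetal double bond) | C=C(OC)C(Cl)=C(OC)O[Si](C)(C)C | intermediate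
6 | 5-propylresorcinol | CCCc1cc(O)cc(O)c1 | starting material
7 | 2,4-dihydroxy-6-propylbenzoic acid | CCCc1cc(O)cc(O)c1C(=O)O | intermediate
8 | tert-butyl 2,4-dihydroxy-6-propylbenzoate | CCCc1cc(O)cc(O)c1C(=O)OC(C)(C)C | intermediate
9 | hex-2-ynoic acid | CCCC#CC(=O)O | starting material
10 | tert-butyl 4-(hex-2-ynoyloxy)-2-hydroxy-6-propylbenzoate | CCCC#CC(=O)Oc1cc(CCC)c(C(=O)OC(C)(C)C)c(O)c1 | intermediate
11 | tert-butyl 4-(hex-2-ynoyloxy)-6-propyl-2-(trimethylsilyloxy)benzoate | CCCC#CC(=O)Oc1cc(CCC)c(C(=O)OC(C)(C)C)c(O[Si](C)(C)C)c1 | intermediate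
12 | tert-butyl 4-{[5-chloro-4,6-dimethoxy-2-propyl-6-(trimethylsilyloxy)cyclohexa-1,4-dien-1-yl]carbonyloxy}-6-propyl-2-(trimethylsilyloxy)benzoate (racemic at the ketal carbon) | CCCC1=C(C(=O)Oc2cc(CCC)c(C(=O)OC(C)(C)C)c(O[Si](C)(C)C)c2)C(OC)(O[Si](C)(C)C)C(Cl)=C(OC)C1 | intermediate
13 | tert-butyl 4-[3-chloro-4-methoxy-6-propyl-2-(trimethylsilyloxy)benzoyloxy]-6-propyl-2-(trimethylsilyloxy)benzoate | CCCc1cc(OC)c(Cl)c(O[Si](C)(C)C)c1C(=O)Oc1cc(CCC)c(C(=O)OC(C)(C)C)c(O[Si](C)(C)C)c1 | intermediate
14 | tert-butyl 4-(3-chloro-2-hydroxy-4-methoxy-6-propylbenzoyloxy)-2-hydroxy-6-propylbenzoate | CCCc1cc(OC(=O)c2c(CCC)cc(OC)c(Cl)c2O)cc(O)c1C(=O)OC(C)(C)C | intermediate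
15 | 3-chlorodivaricatic acid | CCCc1cc(OC(=O)c2c(CCC)cc(OC)c(Cl)c2O)cc(O)c1C(=O)O | target

**Step count**

Total steps: 7. Longest linear sequence: 5 (steps 3, 4, 5, 6, 7 from 5-propylresorcinol); the diene arm (steps 1, 2) joins at step 6.

**Steps most likely to fail, with fallbacks**

Step 6. The cycloaddition to a β-alkyl ynoate may be slower than thermal decay of the diene. The ketene acetal may add in a [2+2] sense. Aromatisation may also proceed by loss of silanol in place of methanol.
The fallback sets out from 6 and 8 and comes back at 14. It makes ring A as the free acid by arene chemistry and joins it to ring B by esterification.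
- Exhaustive O-methylation of 6 (Me2SO4, K2CO3, acetone) should give 1,3-dimethoxy-5-propylbenzene F1.
- Lithiation between the two methoxy groups (n-BuLi, THF, 0 °C) should give 2,6-dimethoxy-4-propylphenyllithium F2.
- Quenching with C2Cl6 should give 2-chloro-1,3-dimethoxy-5-propylbenzene F3.
- Rieche formylation (Cl2CHOMe, TiCl4, CH2Cl2) at either of the two equivalent free positions should give 3-chloro-2,4-dimethoxy-6-propylbenzaldehyde F4.
- BCl3 should cleave only the methyl ether chelated to the aldehyde, giving 3-chloro-2-hydroxy-4-methoxy-6-propylbenzaldehyde F5.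
- Pinnick oxidation (NaClO2, NaH2PO4, 2-methylbut-2-ene) should give 3-chloro-2-hydroxy-4-methoxy-6-propylbenzoic acid F6.
- DCC/DMAP esterification of F6 with the free 4-hydroxyl of 8 returns to 14.

Step 2. γ-Deprotonation of the E/Z enol ether mixture may be incomplete, the α-chloro dienolate may self-condense, and the diene may hydrolyse during isolation.
The fallback sets out from 1 and 10 and comes back at 14. It uses the bis-silyl diene made from the keto ester itself and moves the O-methylation to after the cycloaddition.
- Silylation of 1 (Me3SiCl, Et3N) should give methyl 2-chloro-3-(trimethylsilyloxy)but-2-enoate F7.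
- LiN(i-Pr)2 then Me3SiCl should give 2-chloro-1-methoxy-1,3-bis(trimethylsilyloxy)buta-1,3-diene F8.
- Cycloaddition of F8 with 11 (made from 10 as in step 6) should pass through tert-butyl 4-{[5-chloro-6-methoxy-2-propyl-4,6-bis(trimethylsilyloxy)cyclohexa-1,4-dien-1-yl]carbonyloxy}-6-propyl-2-(trimethylsilyloxy)benzoate F9.
- Loss of methanol should give tert-butyl 4-[3-chloro-6-propyl-2,4-bis(trimethylsilyloxy)benzoyloxy]-6-propyl-2-(trimethylsilyloxy)benzoate F10.
- Dilute acid should give tert-butyl 4-(3-chloro-2,4-dihydroxy-6-propylbenzoyloxy)-2-hydroxy-6-propylbenzoate F11.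
- MeI (1 equiv) with K2CO3 in acetone should methylate the ring A 4-hydroxyl, the only hydroxyl not hydrogen-bonded to a carbonyl, returning to 14.

Step 3. Carboxylation may stop short, may occur between the two hydroxyls, and the β-resorcylic acid may lose CO2 again during acidic work-up and drying.
The fallback sets out from 6 and comes back at 7.
- Vilsmeier–Haack formylation (POCl3, DMF; then aq. NaOAc) should give 2,4-dihydroxy-6-propylbenzaldehyde F12.
- Lindgren oxidation (NaClO2, H2NSO3H as hypochlorite scavenger, aq. dioxane, 0 °C) should then give 7.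

**Further compounds**

F1 | step 6 | 1,3-dimethoxy-5-propylbenzene | CCCc1cc(OC)cc(OC)c1
F2 | step 6 | 2,6-dimethoxy-4-propylphenyllithium | CCCc1cc(OC)c([Li])c(OC)c1
F3 | step 6 | 2-chloro-1,3-dimethoxy-5-propylbenzene | CCCc1cc(OC)c(Cl)c(OC)c1
F4 | step 6 | 3-chloro-2,4-dimethoxy-6-propylbenzaldehyde | CCCc1cc(OC)c(Cl)c(OC)c1C=O
F5 | step 6 | 3-chloro-2-hydroxy-4-methoxy-6-propylbenzaldehyde | CCCc1cc(OC)c(Cl)c(O)c1C=O
F6 | step 6 | 3-chloro-2-hydroxy-4-methoxy-6-propylbenzoic acid | CCCc1cc(OC)c(Cl)c(O)c1C(=O)O
F7 | step 2 | methyl 2-chloro-3-(trimethylsilyloxy)but-2-enoate | COC(=O)C(Cl)=C(C)O[Si](C)(C)C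
F8 | step 2 | 2-chloro-1-methoxy-1,3-bis(trimethylsilyloxy)buta-1,3-diene | C=C(O[Si](C)(C)C)C(Cl)=C(OC)O[Si](C)(C)C
F9 | step 2 | tert-butyl 4-{[5-chloro-6-methoxy-2-propyl-4,6-bis(trimethylsilyloxy)cyclohexa-1,4-dien-1-yl]carbonyloxy}-6-propyl-2-(trimethylsilyloxy)benzoate (racemic) | CCCC1=C(C(=O)Oc2cc(CCC)c(C(=O)OC(C)(C)C)c(O[Si](C)(C)C)c2)C(OC)(O[Si](C)(C)C)C(Cl)=C(O[Si](C)(C)C)C1
F10 | step 2 | tert-butyl 4-[3-chloro-6-propyl-2,4-bis(trimethylsilyloxy)benzoyloxy]-6-propyl-2-(trimethylsilyloxy)benzoate | CCCc1cc(O[Si](C)(C)C)c(Cl)c(O[Si](C)(C)C)c1C(=O)Oc1cc(CCC)c(C(=O)OC(C)(C)C)c(O[Si](C)(C)C)c1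
F11 | step 2 | tert-butyl 4-(3-chloro-2,4-dihydroxy-6-propylbenzoyloxy)-2-hydroxy-6-propylbenzoate | CCCc1cc(OC(=O)c2c(CCC)cc(O)c(Cl)c2O)cc(O)c1C(=O)OC(C)(C)C
F12 | step 3 | 2,4-dihydroxy-6-propylbenzaldehyde | CCCc1cc(O)cc(O)c1C=O
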